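Ring letters with flavan numbering are used throughout: upper unit = ring A (benzo), ring C (pyran), ring B (catechol); lower unit = ring D (benzo), ring F (pyran), ring E (catechol).

## The problem

Target 16 is fisetinidol-(4β→6)-leucofisetinidin. It has two (2R,3S) flavan units joined by a C4(C)–C6(D) bond. The upper unit is a 2,3-trans-3,4-cis 4-arylflavan-3-ol and the lower unit a 2,3-trans-3,4-cis flavan-3,4-diol, six stereocentres in all.

The interflavanyl bond is the hard part. It must form at C6(D) and not at C8(D), and it must be cis to O3(C). Capture of a C4 cation of a 2,3-trans flavan normally occurs anti to O3 and gives the 4α epimer.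

The lower unit is a second liability. Its 4-OH(F) is benzylic and para to the free 7-OH(D), so it ionises as easily as any C4 electrophile used to make the interflavanyl bond. It is also the less stable, 3,4-cis diol epimer.

The stereocentres reduce to a simple pattern. In both pyran rings the two substituents at C3 and C4 are cis to each other and trans to the C2 aryl. Both heterocycles are therefore syn adducts, on the face away from the aryl group, of one and the same (2S)-flav-3-ene: O,O for ring F and O,C for ring C. C2 is the only centre that needs a reagent to set it.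

The feature that makes the key step possible is the chain O3(C)–C3(C)–C4(C)–C6(D)–C7(D)–O7(D). C6(D) is ortho to a free phenol and the new bond is cis to O3(C), so a single boron atom can close this chain to a seven-membered ring and carry C6(D) to C4(C) on the O3 face.

The free catechols, the p-hydroxybenzylic 4-OH(F) and the interflavanyl bond rule out acid and hydrogenolysis at the end. All phenols are therefore carried as silyl ethers and freed with buffered fluoride.

## Retrosynthesis

**16 ⇒ 15.** Five aryl O–Si bonds are cut (one TBS, four TIPS). Silyl ethers are the only phenol protection that can be removed without hydrogen (risk of C4(F)–O hydrogenolysis) or acid (ionisation at C4(F)). The forward step must stay near neutral.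

**15 ⇒ 14.** The C3(F)–O and C4(F)–O bonds are cut and the lower cis-diol becomes the C3(F)=C4(F) alkene of a flav-3-ene. Carrying the diol through the coupling would expose a p-oxybenzylic C–O bond to the Lewis acid that makes the interflavanyl bond. The alkene cannot ionise at C4, so the most fragile function is installed after the C–C bond. The forward reaction must be a syn dihydroxylation anti to the C2(F) aryl.

**14 ⇒ 12 + 11 (through borate 13).** The C4(C)–C6(D) bond is cut, with O3(C) and O7(D) joined through boron in the transition state. A free-cation disconnection at the same bond would give the 4α epimer, because O3 directs the nucleophile to the opposite face. Here O3 is the anchor of the tether, so the same oxygen enforces the 4β configuration. The precursors are epoxide 12 and phenol 11, each a derivative of one monomer. The forward reaction must open the epoxide with retention at C4 and alkylate C6(D), not C8(D) or oxygen.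

**12 ⇒ 10 and 11 ⇒ 10.** The epoxide oxygen of 12 is removed to give the alkene, and the 7-O–H of 11 is re-silylated on paper. Both halves then converge on flavene 10, which has a single stereocentre. The forward reactions are an epoxidation anti to the C2 aryl and a selective cleavage of the aryl TBS ether beside two aryl TIPS ethers.

**10 ⇒ 4 + 9.** The C2–aryl bond is cut. Closing the pyran at O1–C2 or descending from a flavanone would need more steps and a separate source of chirality. This cut attaches the catechol ring and sets the only reagent-controlled stereocentre in one catalytic step on a planar benzopyrylium ion, so racemic acetal 4 is used in full. The forward reaction must select one face of the cation and attack C2, not C4.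

**4 ⇒ 2 ⇒ 1 and 9 ⇒ 6 ⇒ 5.** Umbelliferone 1 supplies ring A (or D) with O1, C2–C4 and the 7-oxygen in place, and needs only silylation and lactone half-reduction/acetalisation. 4-Bromocatechol 5 supplies ring B (or E) after silylation and bromine–lithium exchange/borylation.

## Roads not taken

**Alternative 1:** the biomimetic cut of C4(C)–C6(D) into a C4 cation and a phenolic nucleophile. The forward key step is mild acid treatment of (+)-mollisacacidin A1 (the 3,4-trans diol) with its 3,4-cis epimer A2 as the ring-D nucleophile.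
- A1 and A2 ionise to the same C4 cation, so no acid can activate one and spare the other. The diol configuration of the lower unit scrambles and oligomers form.
- Capture of that cation anti to O3(C) favours the 4α epimer A3 over the target.
- C8(D) competes with C6(D).
- The chosen plan removes all three problems by structure: the nucleophile has no ionisable C4, the aryl group is delivered from O3, and it is delivered only to an ortho carbon.

**Alternative 2:** cut C4(C)–C6(D) as an sp2–sp2 bond. The 4-arylflav-3-ene A4 would be made by Suzuki–Miyaura cross-coupling and then hydroborated and oxidised.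
- Regiochemistry at ring D is unambiguous, but hydroboration adds H and B syn, anti to the C2 aryl. H therefore ends up cis to the new 3-OH and the aryl group trans to it, which is the 4α series of A3, not the target.
- A4 has two flavene double bonds that hydroboration cannot tell apart, and a ring-D C6 boron or halogen handle costs extra steps.
- The chosen plan adds C and O syn across the same double bond, which is exactly the relationship the target has.

**Alternative 3:** the same cut with a covalent silicon tether. In precursor A5, O3(C) of a 4-ethoxy upper unit is tied through Si(i-Pr)2 to O7(D) of an acetonide-protected lower unit. Lewis-acid ionisation at C4(C) and intramolecular Friedel–Crafts closure of the seven-membered ring would follow, then removal of the tether.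
- The stereochemical logic is sound and is the same as in the chosen plan.
- A5 needs two separately made flavans, one oxidised at C4 and one carrying a protected diol.
- It needs separate steps to put the tether on and take it off.
- It needs a strong Lewis acid in the presence of a p-oxybenzylic acetonide, and acid to remove that acetonide from the final labile diol.
- In the chosen plan boron activates the electrophile, acts as the tether and leaves on aqueous work-up, all in one flask, and both partners come from one monomer.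

Key step: step 8

Assumption: in step 5 the sense of induction is set by the choice of tartaric acid enantiomer in the ligand; the enantiomer leading to (2S)-10 is used.

## Route

Step 1
Reactants: 1 umbelliferone (7-hydroxycoumarin)
Product: 2 7-(tert-butyldimethylsilyloxy)coumarin
Conditions: TBSCl, imidazole, DMF, rt
Reagents that add atoms: tert-butyldimethylsilyl chloride, CC(C)(C)[Si](C)(C)Cl
Why: Standard silylation of a phenol; the aryl silyl ether withstands i-Bu2AlH at low temperature and later supplies the donor that stabilises the benzopyrylium ion.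

Step 2
Reactants: 2 7-(tert-butyldimethylsilyloxy)coumarin
Product: 4 2-ethoxy-7-(tert-butyldimethylsilyloxy)-2H-chromene (racemic), via lactol 3 (not isolated)
Conditions: i-Bu2AlH (1.1 equiv), CH2Cl2, −78 °C; Rochelle salt work-up; then EtOH, PPTS (cat.), rt
Reagents that add atoms: ethanol, CCO
Why: Half-reduction of the lactone stops at the aluminium lactolate at −78 °C, and the lactol exchanges OH for OEt under mild acid through the 7-silyloxybenzopyrylium ion (lactone-to-lactol reduction, then acetalisation); the racemic C2 is erased again in step 5.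

Step 3
Reactants: 5 4-bromocatechol
Product: 6 4-bromo-1,2-bis(triisopropylsilyloxy)benzene
Conditions: TIPSOTf (2.3 equiv), 2,6-lutidine, CH2Cl2, 0 °C to rt
Reagents that add atoms: triisopropylsilyl trifluoromethanesulfonate, CC(C)[Si](C(C)C)(C(C)C)OS(=O)(=O)C(F)(F)F
Why: The silyl triflate is reactive enough for the crowded second silylation of the catechol; TIPS is chosen because aryl TIPS ethers outlast the aryl TBS ether in step 6 and still fall to fluoride in step 10.

Step 4
Reactants: 6 4-bromo-1,2-bis(triisopropylsilyloxy)benzene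
Product: 9 diethyl [3,4-bis(triisopropylsilyloxy)phenyl]boronate, via aryllithium 7 (not isolated), via lithium triethoxyborate 8 (not isolated)
Conditions: n-BuLi, THF, −78 °C; B(OEt)3, −78 °C to rt; HCl in Et2O (1.0 equiv), 0 °C; filtration, concentration
Reagents that add atoms: triethyl borate, CCOB(OCC)OCC
Why: Bromine–lithium exchange and borylation; the lithium sits meta and para to the silyloxy groups, so no silyl migration to carbon is possible, and protonation of the ate complex with anhydrous HCl releases the neutral diethyl boronate that step 5 needs.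

Step 5
Reactants: 4 2-ethoxy-7-(tert-butyldimethylsilyloxy)-2H-chromene (racemic); 9 diethyl [3,4-bis(triisopropylsilyloxy)phenyl]boronate
Product: 10 (2S)-2-[3,4-bis(triisopropylsilyloxy)phenyl]-7-(tert-butyldimethylsilyloxy)-2H-chromene
Conditions: 9 (1.5 equiv), Yb(OTf)3 (5 mol%), N,N-dibenzyltartramic acid (6 mol%), EtOAc, −20 °C
Reagents that add atoms: none
Why: Catalytic enantioselective addition of an aryl boronate to a chromene acetal: the Lewis acid/Brønsted acid pair ionises both enantiomers of 4 to the same planar 7-silyloxybenzopyrylium ion, and the electron-rich aryl group migrates to C2 from boron held by the chiral tartrate-derived ligand, which selects the face and sets C2.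

Step 6
Reactants: 10 (2S)-2-[3,4-bis(triisopropylsilyloxy)phenyl]-7-(tert-butyldimethylsilyloxy)-2H-chromene
Product: 11 (2S)-2-[3,4-bis(triisopropylsilyloxy)phenyl]-2H-chromen-7-ol
Conditions: K2CO3 (0.2 equiv), MeOH/THF (1:1), 0 °C, stopped at full conversion; aq. NH4Cl
Reagents that add atoms: none
Why: Base-catalysed methanolysis of aryl silyl ethers is much faster for the unhindered aryl TBS ether than for the two mutually shielding aryl TIPS ethers; low temperature and sub-stoichiometric base keep the acid- and base-sensitive flavene intact.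

Step 7
Reactants: 10 (2S)-2-[3,4-bis(triisopropylsilyloxy)phenyl]-7-(tert-butyldimethylsilyloxy)-2H-chromene
Product: 12 (2R,3S,4S)-2-[3,4-bis(triisopropylsilyloxy)phenyl]-7-(tert-butyldimethylsilyloxy)-3,4-epoxychromane (2,3-trans epoxide, crude, used at once)
Conditions: dimethyldioxirane (1.1 equiv, acetone), CH2Cl2, −40 °C; volatiles removed cold under vacuum
Reagents that add atoms: dimethyldioxirane, CC1(C)OO1
Why: Dioxirane epoxidation of the electron-rich cis-styrenyl double bond under neutral, non-nucleophilic conditions; oxygen enters anti to the C2 aryl, which sets C3 and C4, and the only by-product is acetone, so the labile p-silyloxybenzylic epoxide survives until it is used.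

Step 8
Reactants: 12 (2R,3S,4S)-2-[3,4-bis(triisopropylsilyloxy)phenyl]-7-(tert-butyldimethylsilyloxy)-3,4-epoxychromane; 11 (2S)-2-[3,4-bis(triisopropylsilyloxy)phenyl]-2H-chromen-7-ol
Product: 14 (2R,3S,4S)-2-[3,4-bis(triisopropylsilyloxy)phenyl]-7-(tert-butyldimethylsilyloxy)-4-{(2S)-2-[3,4-bis(triisopropylsilyloxy)phenyl]-7-hydroxy-2H-chromen-6-yl}chroman-3-ol, via triaryl borate 13 (not isolated)
Conditions: 11 (3.0 equiv), B(NMe2)3 (1.0 equiv), toluene, rt then 40 °C under vacuum; then 12 (1.0 equiv), CH2Cl2, −78 to −20 °C; aq. NaHCO3; excess 11 recovered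
Reagents that add atoms: none
Why: The boron atom of triaryl borate 13 binds the oxirane oxygen of 12 and loosens the C4(C)–O bond, which is benzylic and para to the 7-silyloxy group, while the oxygen stays on C3(C) and on boron; one aryloxy ligand then delivers its ortho carbon C6(D) to C4(C) inside this contact ion pair through a seven-membered cyclic transition state (C4–C3–O–B–O–C7(D)–C6(D)), and rearomatisation with proton transfer to the borate, then hydrolysis, releases 14. The closest known reaction type is the aryl-borate-mediated ortho C-alkylation of phenols by aryl oxiranes, a boron-templated Friedel–Crafts alkylation that proceeds with retention at the benzylic carbon. No permanent ring is closed; the transient seven-membered dioxaborepine that holds O3(C) and O7(D) is opened on work-up. The one new stereocentre, C4(C), is controlled by the oxirane oxygen itself: the nucleophile is carried by the boron bound to that oxygen, so the aryl group enters on the face the oxygen leaves, cis to O3(C), which gives the 3,4-cis (4S) configuration, and C2 and C3 are carried over unchanged from 12. The step needs (a) syn over anti capture, secured by the intramolecular delivery; (b) C6(D) over C8(D), secured because C8(D) lies between O7(D) and O1(D) and is the more hindered ortho position; (c) C- over O-alkylation and arene over the C3(F)=C4(F) alkene, secured because only the ortho carbon of the boron-bound ring reaches C4(C) in a small cyclic transition state. Both partners derive from 10, so the bond formation is in effect a dimerisation of one monomer in two oxidation states.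

Step 9
Reactants: 14 the coupled flavan–flavene from step 8
Product: 15 (2R,3S,4S)-2-[3,4-bis(triisopropylsilyloxy)phenyl]-6-{(2R,3S,4S)-2-[3,4-bis(triisopropylsilyloxy)phenyl]-7-(tert-butyldimethylsilyloxy)-3-hydroxychroman-4-yl}chromane-3,4,7-triol
Conditions: OsO4 (5 mol%), N-methylmorpholine N-oxide (1.5 equiv), acetone/H2O, 0 °C to rt; aq. Na2SO3
Reagents that add atoms: osmium tetroxide, O=[Os](=O)(=O)=O; N-methylmorpholine N-oxide, C[N+]1([O-])CCOCC1; water, O
Why: Osmium-catalysed syn dihydroxylation of the only alkene; the [3+2] addition takes the face anti to the C2(F) aryl, as is general for flav-3-enes, and sets C3(F) and C4(F) as the 2,3-trans-3,4-cis diol under neutral conditions that leave the silyl ethers and the new benzylic alcohol alone.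

Step 10
Reactants: 15 the penta-silylated dimer from step 9
Product: 16 (2R,3S,4S)-2-(3,4-dihydroxyphenyl)-6-[(2R,3S,4S)-2-(3,4-dihydroxyphenyl)-3,7-dihydroxy-3,4-dihydro-2H-chromen-4-yl]-3,4-dihydro-2H-chromene-3,4,7-triol (target, CNP0280090.1)
Conditions: TBAF/AcOH (1:1, 6 equiv), THF, 0 °C; size-exclusion chromatography (EtOH/H2O)
Reagents that add atoms: none
Why: Fluoride cleaves all five aryl silyl ethers; buffering with acetic acid keeps the medium near neutral, so the p-hydroxybenzylic 4-OH(F) neither ionises nor eliminates to a quinone methide, and no stereocentre is touched.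

## Compound list

1 | umbelliferone (7-hydroxy-2H-chromen-2-one) | O=C1C=Cc2ccc(O)cc2O1 | starting material
2 | 7-(tert-butyldimethylsilyloxy)-2H-chromen-2-one | O=C1C=Cc2ccc(O[Si](C)(C)C(C)(C)C)cc2O1 | intermediate
3 | 7-(tert-butyldimethylsilyloxy)-2H-chromen-2-ol (racemic lactol) | OC1C=Cc2ccc(O[Si](C)(C)C(C)(C)C)cc2O1 | intermediate
4 | 2-ethoxy-7-(tert-butyldimethylsilyloxy)-2H-chromene (racemic) | CCOC1C=Cc2ccc(O[Si](C)(C)C(C)(C)C)cc2O1 | intermediate
5 | 4-bromocatechol (4-bromobenzene-1,2-diol) | Oc1ccc(Br)cc1O | starting material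
6 | 4-bromo-1,2-bis(triisopropylsilyloxy)benzene | Brc1ccc(O[Si](C(C)C)(C(C)C)C(C)C)c(O[Si](C(C)C)(C(C)C)C(C)C)c1 | intermediate
7 | [3,4-bis(triisopropylsilyloxy)phenyl]lithium | [Li]c1ccc(O[Si](C(C)C)(C(C)C)C(C)C)c(O[Si](C(C)C)(C(C)C)C(C)C)c1 | intermediate
8 | lithium triethoxy[3,4-bis(triisopropylsilyloxy)phenyl]borate | [Li+].CCO[B-](OCC)(OCC)c1ccc(O[Si](C(C)C)(C(C)C)C(C)C)c(O[Si](C(C)C)(C(C)C)C(C)C)c1 | intermediate
9 | diethyl [3,4-bis(triisopropylsilyloxy)phenyl]boronate | CCOB(OCC)c1ccc(O[Si](C(C)C)(C(C)C)C(C)C)c(O[Si](C(C)C)(C(C)C)C(C)C)c1 | intermediate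
10 | (2S)-2-[3,4-bis(triisopropylsilyloxy)phenyl]-7-(tert-butyldimethylsilyloxy)-2H-chromene | CC(C)(C)[Si](C)(C)Oc1ccc2c(c1)O[C@H](c1ccc(O[Si](C(C)C)(C(C)C)C(C)C)c(O[Si](C(C)C)(C(C)C)C(C)C)c1)C=C2 | intermediate
11 | (2S)-2-[3,4-bis(triisopropylsilyloxy)phenyl]-2H-chromen-7-ol | Oc1ccc2c(c1)O[C@H](c1ccc(O[Si](C(C)C)(C(C)C)C(C)C)c(O[Si](C(C)C)(C(C)C)C(C)C)c1)C=C2 | intermediate
12 | (2R,3S,4S)-2-[3,4-bis(triisopropylsilyloxy)phenyl]-7-(tert-butyldimethylsilyloxy)-3,4-epoxychromane | CC(C)(C)[Si](C)(C)Oc1ccc2c(c1)O[C@H](c1ccc(O[Si](C(C)C)(C(C)C)C(C)C)c(O[Si](C(C)C)(C(C)C)C(C)C)c1)[C@H]1O[C@@H]21 | intermediate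
13 | tris{(2S)-2-[3,4-bis(triisopropylsilyloxy)phenyl]-2H-chromen-7-yl} borate | B(Oc1ccc2c(c1)O[C@H](c1ccc(O[Si](C(C)C)(C(C)C)C(C)C)c(O[Si](C(C)C)(C(C)C)C(C)C)c1)C=C2)(Oc1ccc2c(c1)O[C@H](c1ccc(O[Si](C(C)C)(C(C)C)C(C)C)c(O[Si](C(C)C)(C(C)C)C(C)C)c1)C=C2)Oc1ccc2c(c1)O[C@H](c1ccc(O[Si](C(C)C)(C(C)C)C(C)C)c(O[Si](C(C)C)(C(C)C)C(C)C)c1)C=C2 | intermediate
14 | (2R,3S,4S)-2-[3,4-bis(triisopropylsilyloxy)phenyl]-7-(tert-butyldimethylsilyloxy)-4-{(2S)-2-[3,4-bis(triisopropylsilyloxy)phenyl]-7-hydroxy-2H-chromen-6-yl}chroman-3-ol | CC(C)(C)[Si](C)(C)Oc1ccc2c(c1)O[C@H](c1ccc(O[Si](C(C)C)(C(C)C)C(C)C)c(O[Si](C(C)C)(C(C)C)C(C)C)c1)[C@@H](O)[C@H]2c1cc2c(cc1O)O[C@H](c1ccc(O[Si](C(C)C)(C(C)C)C(C)C)c(O[Si](C(C)C)(C(C)C)C(C)C)c1)C=C2 | intermediate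
15 | (2R,3S,4S)-2-[3,4-bis(triisopropylsilyloxy)phenyl]-6-{(2R,3S,4S)-2-[3,4-bis(triisopropylsilyloxy)phenyl]-7-(tert-butyldimethylsilyloxy)-3-hydroxychroman-4-yl}chromane-3,4,7-triol | CC(C)(C)[Si](C)(C)Oc1ccc2c(c1)O[C@H](c1ccc(O[Si](C(C)C)(C(C)C)C(C)C)c(O[Si](C(C)C)(C(C)C)C(C)C)c1)[C@@H](O)[C@H]2c1cc2c(cc1O)O[C@H](c1ccc(O[Si](C(C)C)(C(C)C)C(C)C)c(O[Si](C(C)C)(C(C)C)C(C)C)c1)[C@@H](O)[C@H]2O | intermediate
16 | (2R,3S,4S)-2-(3,4-dihydroxyphenyl)-6-[(2R,3S,4S)-2-(3,4-dihydroxyphenyl)-3,7-dihydroxy-3,4-dihydro-2H-chromen-4-yl]-3,4-dihydro-2H-chromene-3,4,7-triol | Oc1ccc2c(c1)O[C@H](c1ccc(O)c(O)c1)[C@@H](O)[C@H]2c1cc2c(cc1O)O[C@H](c1ccc(O)c(O)c1)[C@@H](O)[C@H]2O | target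

## Step count and least certain steps

Total: 10 steps. Longest linear sequence: 7 steps (steps 1, 2, 5, 7, 8, 9, 10 from umbelliferone; the branch from 4-bromocatechol through steps 3, 4, 5, 7, 8, 9, 10 is equally long).

**Step 8 (key step).** What may go wrong:
- loss of facial control if the 7-silyloxy-stabilised C4 cation escapes the boron-bound ion pair and is captured intermolecularly from the face anti to O3;
- a 1,2-hydride shift from C3 to C4 (Meinwald-type rearrangement to the flavan-3-one);
- O-alkylation in place of C-alkylation;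
- attack of the cation on the flavene double bond of a neighbouring ligand.

Fallback: a covalent silicon tether that keeps the same stereochemical logic but separates activation from delivery. It sets out from 12 and returns at 16.
- 12 is opened with methanol at low temperature to the 4-methoxyflavan-3-ol F1. The C4 epimer mixture is immaterial because C4 is re-ionised later.
- O3 of F1 and O7 of phenol 11 are joined with i-Pr2SiCl2/imidazole to the mixed silylene acetal F2.
- TMSOTf (cat.) or BF3·OEt2 in CH2Cl2 at −78 °C ionises C4(C), and intramolecular Friedel–Crafts closure of the seven-membered ring gives the bridged 3,4-cis dimer F3.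
- Catalytic OsO4/N-methylmorpholine N-oxide dihydroxylation gives the diol F4.
- Buffered TBAF removes the bridge together with all aryl silyl ethers and gives 16.

**Step 5.** What may go wrong: erosion of enantioselectivity by an uncatalysed aryl transfer to the strongly stabilised 7-silyloxybenzopyrylium ion, competing attack at C4, or racemisation of the product by Lewis-acid ionisation of its allylic, benzylic C2–O1 bond. Fallback: resolution in place of asymmetric catalysis, setting out from 4 and 9 and returning at 10. The arylation is run with an achiral Lewis acid (BF3·OEt2, CH2Cl2, −40 °C) to give the racemic flavene F5, and the enantiomers are separated by preparative chromatography on a chiral stationary phase; the (2S) enantiomer is 10.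

**Step 6.** What may go wrong: incomplete discrimination between the aryl TBS and aryl TIPS ethers, or base-induced ring opening of the 7-hydroxyflavene through its phenoxide. Fallback: an ester in place of the silyl ether at O7, setting out from 4 and returning at 11.
- 4 is converted in one pot with CsF/Ac2O in DMF into 7-acetoxy-2-ethoxy-2H-chromene F6.
- Arylation with 9 under the conditions of step 5 gives the 7-acetoxyflavene F7.
- Aminolysis with NH3 in MeOH at 0 °C, which leaves aryl TIPS ethers untouched, gives 11.

**Step 9.** What may go wrong: oxidation of the free, electron-rich ring-D phenol by the osmium/N-oxide system, or epimerisation at C4(F) through quinone-methide formation from the free p-hydroxybenzylic diol in the mildly basic aqueous medium. Fallback: remove the free phenol before the oxidation, setting out from 14 and returning at 16.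
- 14 is silylated at O7(D) (TBSCl, imidazole, DMF) to the bis-TBS ether F8.
- Dihydroxylation as in step 9 gives the diol F9.
- The fluoride treatment of step 10 gives 16.

## Further compounds

F1 | step 8 | (2R,3S)-2-[3,4-bis(triisopropylsilyloxy)phenyl]-7-(tert-butyldimethylsilyloxy)-4-methoxychroman-3-ol (C4 epimer mixture) | CC(C)(C)[Si](C)(C)Oc1ccc2c(c1)O[C@H](c1ccc(O[Si](C(C)C)(C(C)C)C(C)C)c(O[Si](C(C)C)(C(C)C)C(C)C)c1)[C@@H](O)C2OC
F2 | step 8 | mixed diisopropylsilylene acetal joining O3 of F1 to O7 of 11 | CC(C)(C)[Si](C)(C)Oc1ccc2c(c1)O[C@H](c1ccc(O[Si](C(C)C)(C(C)C)C(C)C)c(O[Si](C(C)C)(C(C)C)C(C)C)c1)[C@@H](O[Si](C(C)C)(C(C)C)Oc1ccc3c(c1)O[C@H](c1ccc(O[Si](C(C)C)(C(C)C)C(C)C)c(O[Si](C(C)C)(C(C)C)C(C)C)c1)C=C3)C2OC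
F3 | step 8 | O3(C),O7(D)-diisopropylsilylene-bridged 3,4-cis flavan–flavene dimer | CC(C)(C)[Si](C)(C)Oc1ccc2c(c1)O[C@H](c1ccc(O[Si](C(C)C)(C(C)C)C(C)C)c(O[Si](C(C)C)(C(C)C)C(C)C)c1)[C@@H](O[Si](C(C)C)(C(C)C)O5)[C@H]2c1cc2c(cc15)O[C@H](c1ccc(O[Si](C(C)C)(C(C)C)C(C)C)c(O[Si](C(C)C)(C(C)C)C(C)C)c1)C=C2
F4 | step 8 | O3(C),O7(D)-diisopropylsilylene-bridged dimer with the 3,4-cis diol in ring F | CC(C)(C)[Si](C)(C)Oc1ccc2c(c1)O[C@H](c1ccc(O[Si](C(C)C)(C(C)C)C(C)C)c(O[Si](C(C)C)(C(C)C)C(C)C)c1)[C@@H](O[Si](C(C)C)(C(C)C)O5)[C@H]2c1cc2c(cc15)O[C@H](c1ccc(O[Si](C(C)C)(C(C)C)C(C)C)c(O[Si](C(C)C)(C(C)C)C(C)C)c1)[C@@H](O)[C@H]2O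
F5 | step 5 | racemic 2-[3,4-bis(triisopropylsilyloxy)phenyl]-7-(tert-butyldimethylsilyloxy)-2H-chromene | CC(C)(C)[Si](C)(C)Oc1ccc2c(c1)OC(c1ccc(O[Si](C(C)C)(C(C)C)C(C)C)c(O[Si](C(C)C)(C(C)C)C(C)C)c1)C=C2
F6 | step 6 | 2-ethoxy-2H-chromen-7-yl acetate (racemic) | CCOC1C=Cc2ccc(OC(C)=O)cc2O1
F7 | step 6 | (2S)-2-[3,4-bis(triisopropylsilyloxy)phenyl]-2H-chromen-7-yl acetate | CC(=O)Oc1ccc2c(c1)O[C@H](c1ccc(O[Si](C(C)C)(C(C)C)C(C)C)c(O[Si](C(C)C)(C(C)C)C(C)C)c1)C=C2
F8 | step 9 | 7(D)-O-tert-butyldimethylsilyl ether of 14 | CC(C)(C)[Si](C)(C)Oc1ccc2c(c1)O[C@H](c1ccc(O[Si](C(C)C)(C(C)C)C(C)C)c(O[Si](C(C)C)(C(C)C)C(C)C)c1)[C@@H](O)[C@H]2c1cc2c(cc1O[Si](C)(C)C(C)(C)C)O[C@H](c1ccc(O[Si](C(C)C)(C(C)C)C(C)C)c(O[Si](C(C)C)(C(C)C)C(C)C)c1)C=C2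
F9 | step 9 | 7(D)-O-tert-butyldimethylsilyl ether of 15 | CC(C)(C)[Si](C)(C)Oc1ccc2c(c1)O[C@H](c1ccc(O[Si](C(C)C)(C(C)C)C(C)C)c(O[Si](C(C)C)(C(C)C)C(C)C)c1)[C@@H](O)[C@H]2c1cc2c(cc1O[Si](C)(C)C(C)(C)C)O[C@H](c1ccc(O[Si](C(C)C)(C(C)C)C(C)C)c(O[Si](C(C)C)(C(C)C)C(C)C)c1)[C@@H](O)[C@H]2O
A1 | alternative 1 | (+)-mollisacacidin, (2R,3S,4R)-2-(3,4-dihydroxyphenyl)chromane-3,4,7-triol | Oc1ccc2c(c1)O[C@H](c1ccc(O)c(O)c1)[C@@H](O)[C@@H]2O
A2 | alternative 1 | (2R,3S,4S)-2-(3,4-dihydroxyphenyl)chromane-3,4,7-triol (3,4-cis leucofisetinidin) | Oc1ccc2c(c1)O[C@H](c1ccc(O)c(O)c1)[C@@H](O)[C@H]2O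
A3 | alternative 1 | fisetinidol-(4α→6)-leucofisetinidin, the C4(C) epimer of the target | Oc1ccc2c(c1)O[C@H](c1ccc(O)c(O)c1)[C@@H](O)[C@@H]2c1cc2c(cc1O)O[C@H](c1ccc(O)c(O)c1)[C@@H](O)[C@H]2O
A4 | alternative 2 | silyl-protected 4-(flav-3-en-6-yl)flav-3-ene | CC(C)(C)[Si](C)(C)Oc1ccc2c(c1)O[C@H](c1ccc(O[Si](C(C)C)(C(C)C)C(C)C)c(O[Si](C(C)C)(C(C)C)C(C)C)c1)C=C2c1cc2c(cc1O[Si](C)(C)C(C)(C)C)O[C@H](c1ccc(O[Si](C(C)C)(C(C)C)C(C)C)c(O[Si](C(C)C)(C(C)C)C(C)C)c1)C=C2
A5 | alternative 3 | diisopropylsilylene acetal joining O3(C) of 7,3',4'-tri-O-benzyl-4-ethoxyfisetinidol to O7(D) of 3',4'-di-O-benzyl-3,4-O-isopropylidene-(2R,3S,4S)-leucofisetinidin | C(c1ccccc1)Oc1ccc2c(c1)O[C@H](c1ccc(OCc3ccccc3)c(OCc3ccccc3)c1)[C@@H](O[Si](C(C)C)(C(C)C)Oc1ccc3c(c1)O[C@H](c1ccc(OCc4ccccc4)c(OCc4ccccc4)c1)[C@H]1OC(C)(C)O[C@@H]31)C2OCC
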